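The route rests on opening the pyran ring of ring B at its two bonds to the benzene ring, C4–C4a and O1–C8a (isoflavone C3' and C4'). One operation makes both: 3-methoxybenzyne, released from a 2-silylaryl triflate, takes up the C=O of 3-methylbut-2-enal, and the resulting benzoxete opens and recloses by oxa-6π-electrocyclization to the 2,2-dimethyl-2H-chromene. The step exploits the oxygen on C2' of ring B, which flanks the aryne and decides which aryne carbon receives O and which C. The chromene is borylated and joined to a 3,6-diiodochromone; the C6 iodide then accepts the 3-hydroxy-3-methylbutyl chain.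

Key step: step 1

Remark: kanzonol T has no stereocentre and no stereogenic double bond (its only non-aromatic C=C lies in the six-membered pyran ring), so it is achiral and no stereocontrol is needed.

**Step 1**
Reactants: 1 3-methoxy-2-(trimethylsilyl)phenyl trifluoromethanesulfonate; 2 3-methylbut-2-enal
Product: 6 5-methoxy-2,2-dimethyl-2H-chromene, via 3-methoxybenzyne 3 (not isolated), via benzoxete 4 (not isolated), via ortho-quinone methide 5 (not isolated)
Conditions: CsF (3 equiv), 2 (4 equiv), MeCN, rt → 50 °C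
Reagents that add atoms: none
Why: Fluoride attacks silicon of 1 and expels triflate to give aryne 3; the carbonyl oxygen of 2 adds to the aryne carbon remote from OMe (future C8a) because the aryl anion then sits on the carbon flanked by the inductively withdrawing OMe (future C4a), and this anion closes on the carbonyl carbon to give benzoxete 4 (stepwise formal [2+2]). Thermal 4π-electrocyclic opening of the strained oxete gives ortho-quinone methide 5, whose O=C–C=C–C=CMe2 array closes the pyran ring by a disrotatory oxa-6π-electrocyclization that forms O1–C2 and restores the benzene ring. The closest known reaction type is the annulation of silylaryl-triflate-derived arynes with α,β-unsaturated aldehydes to 2H-chromenes (aryne insertion into C=O). No stereocentre is formed. The step needs regioselectivity on the aryne, secured by the methoxy group next to the triple bond (the later 2'-oxygen), and chemoselectivity for C=O addition over ene reaction or fluoride-induced self-condensation of 2, which the excess of aldehyde and the mild CsF/MeCN conditions should favour.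

**Step 2**
Reactants: 6 5-methoxy-2,2-dimethyl-2H-chromene
Product: 7 2,2-dimethyl-2H-chromen-5-ol
Conditions: NaSEt (3 equiv), DMF, 130 °C; then cold 1 M HCl to pH 5
Reagents that add atoms: none
Why: SN2 demethylation of the aryl methyl ether by thiolate should proceed cleanly because the chromene offers no electrophilic or base-labile site.

**Step 3**
Reactants: 7 2,2-dimethyl-2H-chromen-5-ol
Product: 8 5-(methoxymethoxy)-2,2-dimethyl-2H-chromene
Conditions: NaH, MOMCl, DMF, 0 °C → rt
Reagents that add atoms: chloromethyl methyl ether (MOMCl), COCCl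
Why: Williamson O-alkylation of the phenoxide installs the MOM group, which serves both as protecting group and as director for the next step.

**Step 4**
Reactants: 8 5-(methoxymethoxy)-2,2-dimethyl-2H-chromene
Product: 10 2-[5-(methoxymethoxy)-2,2-dimethyl-2H-chromen-6-yl]-4,4,5,5-tetramethyl-1,3,2-dioxaborolane, via aryllithium 9 (not isolated)
Conditions: n-BuLi, TMEDA, THF, −78 → 0 °C; then i-PrOBpin, −78 °C → rt; H2O
Reagents that add atoms: 2-isopropoxy-4,4,5,5-tetramethyl-1,3,2-dioxaborolane, CC(C)OB1OC(C)(C)C(C)(C)O1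
Why: Directed ortho-metalation by the OMOM group should lithiate C6, the only free aromatic position ortho to it, and the aryllithium is trapped as the pinacol boronate.

**Step 5**
Reactants: 11 1-(2,4,6-trihydroxyphenyl)ethan-1-one
Product: 12 1-[2,6-dihydroxy-4-(methoxymethoxy)phenyl]ethan-1-one
Conditions: MOMCl (1.05 equiv), i-Pr2NEt, THF, 0 °C
Reagents that add atoms: chloromethyl methyl ether (MOMCl), COCCl
Why: Selective O-alkylation should occur at the 4-OH, the only hydroxyl not hydrogen-bonded to the acetyl group and the most acidic one.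

**Step 6**
Reactants: 12 1-[2,6-dihydroxy-4-(methoxymethoxy)phenyl]ethan-1-one
Product: 13 (E)-1-[2,6-dihydroxy-4-(methoxymethoxy)phenyl]-3-(dimethylamino)prop-2-en-1-one
Conditions: DMF-DMA (2 equiv), toluene, 90 °C
Reagents that add atoms: N,N-dimethylformamide dimethyl acetal, COC(OC)N(C)C
Why: Condensation of the methyl ketone with the formamide acetal gives the enaminone, the chelated phenols being poor substrates for O-methylation at this temperature.

**Step 7**
Reactants: 13 (E)-1-[2,6-dihydroxy-4-(methoxymethoxy)phenyl]-3-(dimethylamino)prop-2-en-1-one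
Product: 14 5-hydroxy-3-iodo-7-(methoxymethoxy)-4H-chromen-4-one
Conditions: I2 (1.1 equiv), CHCl3, rt
Reagents that add atoms: iodine, II
Why: Iodination of the enaminone α-carbon followed by addition–elimination cyclization of a phenol with loss of dimethylamine (Gammill 3-iodochromone synthesis) should give one chromone, since the two hydroxyls of 13 are equivalent by symmetry.

**Step 8**
Reactants: 14 5-hydroxy-3-iodo-7-(methoxymethoxy)-4H-chromen-4-one
Product: 15 5-hydroxy-3,6-diiodo-7-(methoxymethoxy)-4H-chromen-4-one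
Conditions: BnMe3N·ICl2 (1.05 equiv), CaCO3, CH2Cl2–MeOH, rt
Reagents that add atoms: benzyltrimethylammonium dichloroiodate, C[N+](C)(C)Cc1ccccc1.Cl[I-]Cl
Why: Electrophilic aromatic iodination of 5-hydroxy-7-alkoxychromones with this reagent is directed ortho to the free chelated 5-OH, so C6 and not C8 should be iodinated.

**Step 9**
Reactants: 15 5-hydroxy-3,6-diiodo-7-(methoxymethoxy)-4H-chromen-4-one; 10 2-[5-(methoxymethoxy)-2,2-dimethyl-2H-chromen-6-yl]-4,4,5,5-tetramethyl-1,3,2-dioxaborolane
Product: 16 5-hydroxy-6-iodo-7-(methoxymethoxy)-3-[5-(methoxymethoxy)-2,2-dimethyl-2H-chromen-6-yl]-4H-chromen-4-one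
Conditions: 10 (1.05 equiv), Pd(PPh3)4 (5 mol%), aq. Na2CO3, DME, 50 °C
Reagents that add atoms: none
Why: In this Suzuki–Miyaura coupling, oxidative addition should take place at the carbonyl-activated vinylic C3–I well before the C6–I, which is flanked by two oxygen substituents on an electron-rich ring.

**Step 10**
Reactants: 16 5-hydroxy-6-iodo-7-(methoxymethoxy)-3-[5-(methoxymethoxy)-2,2-dimethyl-2H-chromen-6-yl]-4H-chromen-4-one; 17 2-methylbut-3-en-2-ol
Product: 19 5-hydroxy-6-(3-hydroxy-3-methylbutyl)-7-(methoxymethoxy)-3-[5-(methoxymethoxy)-2,2-dimethyl-2H-chromen-6-yl]-4H-chromen-4-one, via alkylborane 18 (not isolated)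
Conditions: 17 (3.0 equiv), 9-BBN-H (2.8 equiv), THF, 0 °C → rt; then 16, Pd(OAc)2 (5 mol%), SPhos (10 mol%), aq. K3PO4, THF, 60 °C
Reagents that add atoms: none
Why: Anti-Markovnikov hydroboration of the terminal alkene and B-alkyl Suzuki–Miyaura coupling at the remaining aryl iodide deliver the saturated chain directly, the alkene being kept in excess over 9-BBN so that no B–H reaches the chromene alkene or the chromone.

**Step 11**
Reactants: 19 5-hydroxy-6-(3-hydroxy-3-methylbutyl)-7-(methoxymethoxy)-3-[5-(methoxymethoxy)-2,2-dimethyl-2H-chromen-6-yl]-4H-chromen-4-one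
Product: 20 kanzonol T, 5,7-dihydroxy-6-(3-hydroxy-3-methylbutyl)-3-(5-hydroxy-2,2-dimethyl-2H-chromen-6-yl)-4H-chromen-4-one
Conditions: 1 M HCl, MeOH–THF, 35 °C
Reagents that add atoms: none
Why: Acid-catalysed transacetalization of the two aryl MOM ethers to methanol frees the 7- and 2'-hydroxyls under dilute, cool conditions that the chromene and the tertiary alcohol should tolerate.

**Compound list**
1 | 3-methoxy-2-(trimethylsilyl)phenyl trifluoromethanesulfonate | COc1cccc(OS(=O)(=O)C(F)(F)F)c1[Si](C)(C)C | starting material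
2 | 3-methylbut-2-enal | CC(C)=CC=O | starting material
3 | 3-methoxybenzyne (1-methoxycyclohexa-1,3-dien-5-yne) | COC1=CC=CC#C1 | intermediate (not isolated)
4 | 3-methoxy-2-(2-methylprop-1-en-1-yl)-2H-benzo[b]oxete | COc1cccc2OC(C=C(C)C)c12 | intermediate (not isolated)
5 | (6Z)-5-methoxy-6-(3-methylbut-2-en-1-ylidene)cyclohexa-2,4-dien-1-one | COC1=CC=CC(=O)/C1=C\C=C(C)C | intermediate (not isolated)
6 | 5-methoxy-2,2-dimethyl-2H-chromene | COc1cccc2OC(C)(C)C=Cc12 | intermediate
7 | 2,2-dimethyl-2H-chromen-5-ol | Oc1cccc2OC(C)(C)C=Cc12 | intermediate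
8 | 5-(methoxymethoxy)-2,2-dimethyl-2H-chromene | COCOc1cccc2OC(C)(C)C=Cc12 | intermediate
9 | [5-(methoxymethoxy)-2,2-dimethyl-2H-chromen-6-yl]lithium | COCOc1c([Li])ccc2OC(C)(C)C=Cc12 | intermediate (not isolated)
10 | 2-[5-(methoxymethoxy)-2,2-dimethyl-2H-chromen-6-yl]-4,4,5,5-tetramethyl-1,3,2-dioxaborolane | COCOc1c(B2OC(C)(C)C(C)(C)O2)ccc2OC(C)(C)C=Cc12 | intermediate
11 | 1-(2,4,6-trihydroxyphenyl)ethan-1-one | CC(=O)c1c(O)cc(O)cc1O | starting material
12 | 1-[2,6-dihydroxy-4-(methoxymethoxy)phenyl]ethan-1-one | CC(=O)c1c(O)cc(OCOC)cc1O | intermediate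
13 | (E)-1-[2,6-dihydroxy-4-(methoxymethoxy)phenyl]-3-(dimethylamino)prop-2-en-1-one | CN(C)/C=C/C(=O)c1c(O)cc(OCOC)cc1O | intermediate
14 | 5-hydroxy-3-iodo-7-(methoxymethoxy)-4H-chromen-4-one | COCOc1cc(O)c2c(c1)occ(I)c2=O | intermediate
15 | 5-hydroxy-3,6-diiodo-7-(methoxymethoxy)-4H-chromen-4-one | COCOc1cc2occ(I)c(=O)c2c(O)c1I | intermediate
16 | 5-hydroxy-6-iodo-7-(methoxymethoxy)-3-[5-(methoxymethoxy)-2,2-dimethyl-2H-chromen-6-yl]-4H-chromen-4-one | COCOc1cc2occ(-c3ccc4OC(C)(C)C=Cc4c3OCOC)c(=O)c2c(O)c1I | intermediate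
17 | 2-methylbut-3-en-2-ol | CC(C)(O)C=C | starting material
18 | 4-(9-borabicyclo[3.3.1]nonan-9-yl)-2-methylbutan-2-ol | CC(C)(O)CCB1C2CCCC1CCC2 | intermediate (not isolated)
19 | 5-hydroxy-6-(3-hydroxy-3-methylbutyl)-7-(methoxymethoxy)-3-[5-(methoxymethoxy)-2,2-dimethyl-2H-chromen-6-yl]-4H-chromen-4-one | COCOc1cc2occ(-c3ccc4OC(C)(C)C=Cc4c3OCOC)c(=O)c2c(O)c1CCC(C)(C)O | intermediate
20 | kanzonol T | CC(C)(O)CCc1c(O)cc2occ(-c3ccc4c(c3O)C=CC(C)(C)O4)c(=O)c2c1O | target

**Step count and risks**
Total step count: 11. Longest linear sequence: 7 steps (steps 5–11 from 11, or steps 1–4 and 9–11 from 1).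

Steps most likely to fail:

1. Step 10. Oxidative addition at the C6–I bond, which has two ortho substituents and sits next to a phenoxide, may be slow, and β-hydride elimination of the alkylpalladium with protodeiodination may then win. The fallback installs the chain at the acetophenone stage by Sonogashira coupling and hydrogenation, before any chromene alkene is present. It sets out from 12.
   - Mono-benzylation (BnBr, K2CO3, DMF) should give 1-[2-(benzyloxy)-6-hydroxy-4-(methoxymethoxy)phenyl]ethan-1-one F1.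
   - Iodination ortho to the remaining chelated hydroxyl (BnMe3N·ICl2, CaCO3) should give 1-[6-(benzyloxy)-2-hydroxy-3-iodo-4-(methoxymethoxy)phenyl]ethan-1-one F2.
   - MOM protection (NaH, MOMCl) should give 1-[6-(benzyloxy)-3-iodo-2,4-bis(methoxymethoxy)phenyl]ethan-1-one F3.
   - Sonogashira coupling with 2-methylbut-3-yn-2-ol (Pd(PPh3)2Cl2, CuI, Et3N, 60 °C) should give 1-[6-(benzyloxy)-3-(3-hydroxy-3-methylbut-1-yn-1-yl)-2,4-bis(methoxymethoxy)phenyl]ethan-1-one F4.
   - Hydrogenation (H2, Pd/C, EtOAc) saturates the alkyne and removes the benzyl group to give 1-[6-hydroxy-3-(3-hydroxy-3-methylbutyl)-2,4-bis(methoxymethoxy)phenyl]ethan-1-one F5, whose only free hydroxyl is the one next to an aromatic C–H.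
   - DMF-DMA then gives (E)-3-(dimethylamino)-1-[6-hydroxy-3-(3-hydroxy-3-methylbutyl)-2,4-bis(methoxymethoxy)phenyl]prop-2-en-1-one F6, and iodine gives 6-(3-hydroxy-3-methylbutyl)-3-iodo-5,7-bis(methoxymethoxy)-4H-chromen-4-one F7.
   - Suzuki coupling with 10 gives 6-(3-hydroxy-3-methylbutyl)-5,7-bis(methoxymethoxy)-3-[5-(methoxymethoxy)-2,2-dimethyl-2H-chromen-6-yl]-4H-chromen-4-one F8, which is deprotected under the conditions of step 11 and comes back to the route at 20.

2. Step 1. Fluoride may trigger self-condensation of the enolisable enal, the aryne may undergo an ene reaction with the allylic methyl groups, or a second aryne may consume the quinone methide before it cyclizes. The fallback keeps the aryne insertion into a C=O bond but separates it from the pyran closure. It sets out from 1.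
   - Treatment with CsF in DMF and aqueous work-up should give 2-hydroxy-6-methoxybenzaldehyde F9 by insertion into the formamide C=O and hydrolysis; both bonds to the ring are still made in one operation.
   - Addition of 2-methylprop-1-en-1-ylmagnesium bromide (2.2 equiv, THF, 0 °C) gives 2-(1-hydroxy-3-methylbut-2-en-1-yl)-3-methoxyphenol F10, racemic, its stereocentre being lost in the next operation.
   - Warming with a trace of acid or on silica dehydrates this to the ortho-quinone methide, which electrocyclizes to 6, where the route is rejoined.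

3. Step 11. Under the acid needed for MOM cleavage the tertiary alcohol may ionize and be captured by the neighbouring 5- or 7-hydroxyl with closure of a dimethylchroman ring. The fallback reverses the order so that the tertiary alcohol never meets acid. It sets out from 16.
   - The MOM groups are removed first (HCl, MeOH, 50 °C) to give 5,7-dihydroxy-3-(5-hydroxy-2,2-dimethyl-2H-chromen-6-yl)-6-iodo-4H-chromen-4-one F11.
   - B-alkyl Suzuki coupling with alkylborane 18 (Pd(OAc)2, SPhos, excess aq. K3PO4, THF, 60 °C) is then the last operation and comes back to the route at 20.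

**Further compounds**
F1 | step 10 | 1-[2-(benzyloxy)-6-hydroxy-4-(methoxymethoxy)phenyl]ethan-1-one | CC(=O)c1c(O)cc(OCOC)cc1OCc1ccccc1
F2 | step 10 | 1-[6-(benzyloxy)-2-hydroxy-3-iodo-4-(methoxymethoxy)phenyl]ethan-1-one | CC(=O)c1c(O)c(I)c(OCOC)cc1OCc1ccccc1
F3 | step 10 | 1-[6-(benzyloxy)-3-iodo-2,4-bis(methoxymethoxy)phenyl]ethan-1-one | CC(=O)c1c(OCOC)c(I)c(OCOC)cc1OCc1ccccc1
F4 | step 10 | 1-[6-(benzyloxy)-3-(3-hydroxy-3-methylbut-1-yn-1-yl)-2,4-bis(methoxymethoxy)phenyl]ethan-1-one | CC(=O)c1c(OCOC)c(C#CC(C)(C)O)c(OCOC)cc1OCc1ccccc1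
F5 | step 10 | 1-[6-hydroxy-3-(3-hydroxy-3-methylbutyl)-2,4-bis(methoxymethoxy)phenyl]ethan-1-one | CC(=O)c1c(OCOC)c(CCC(C)(C)O)c(OCOC)cc1O
F6 | step 10 | (E)-3-(dimethylamino)-1-[6-hydroxy-3-(3-hydroxy-3-methylbutyl)-2,4-bis(methoxymethoxy)phenyl]prop-2-en-1-one | CN(C)/C=C/C(=O)c1c(OCOC)c(CCC(C)(C)O)c(OCOC)cc1O
F7 | step 10 | 6-(3-hydroxy-3-methylbutyl)-3-iodo-5,7-bis(methoxymethoxy)-4H-chromen-4-one | COCOc1cc2occ(I)c(=O)c2c(OCOC)c1CCC(C)(C)O
F8 | step 10 | 6-(3-hydroxy-3-methylbutyl)-5,7-bis(methoxymethoxy)-3-[5-(methoxymethoxy)-2,2-dimethyl-2H-chromen-6-yl]-4H-chromen-4-one | COCOc1cc2occ(-c3ccc4OC(C)(C)C=Cc4c3OCOC)c(=O)c2c(OCOC)c1CCC(C)(C)O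
F9 | step 1 | 2-hydroxy-6-methoxybenzaldehyde | COc1cccc(O)c1C=O
F10 | step 1 | 2-(1-hydroxy-3-methylbut-2-en-1-yl)-3-methoxyphenol (racemic) | COc1cccc(O)c1C(O)C=C(C)C
F11 | step 11 | 5,7-dihydroxy-3-(5-hydroxy-2,2-dimethyl-2H-chromen-6-yl)-6-iodo-4H-chromen-4-one | Oc1cc2occ(-c3ccc4OC(C)(C)C=Cc4c3O)c(=O)c2c(O)c1I
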